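## Structural features

The target is a flavanone. Aromatic ring A is fused to the dihydropyranone ring C (O1, C2, C3, C4, C4a, C8a), C2 carries the phenyl ring B, and ring A is fully substituted: OH at C5, CH3 at C6, OH at C7 and, at C8, the methine C9 of a 3-methylbutyl chain. C9 is also bonded to C1' of ring D, an enolised 4,4,6,6-tetramethylcyclohexane-1,3,5-trione (syncarpic acid), so C9 holds ring A, ring D and an isobutyl group. The two stereocentres, C2 (R) and C9 (S), are not neighbours; they stand in a 1,5-relationship across C8, C8a and O1, so each needs its own source of asymmetry. Both are labile: C2 epimerises under base by retro-oxa-Michael opening to the 2'-hydroxychalcone. C9 is benzylic to an electron-rich phenol ring and alpha to a vinylogous acid, and can ionise by retro-Michael cleavage under acid, base or heat whenever an ortho or para oxygen of ring A is free. The ring D enol is about as acidic as a carboxylic acid, quenches bases and hydrides and can autoxidise at C1', and the 7-OH/enol OH pair can condense to a xanthene under acid. The real difficulty is a hexasubstituted ring A whose four different substituents must be placed without ambiguity, combined with two remote and individually fragile stereocentres. The key step exploits two facts: the C2–C3–C4 unit of ring C spans O1 and C4a with C4 at the oxidation level of carbon monoxide, and in the side-chain-bearing phenol the future C4a is the single ring A carbon still carrying hydrogen, flanked by the single free hydroxyl (the later O1).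

## Logic of the disconnections

**20 back to 19.** The O5–CH2Ph and O7–CH2Ph bonds are cut. The ring A hydroxyls must stay masked through electrophilic iodination, palladium catalysis in an amine and a hydride reduction. Benzyl is the one mask that leaves under neutral conditions, where neither C2 nor C9 can ionise. The gain is that every earlier intermediate has one free phenol only, the one that becomes O1. The forward step must leave the C4 ketone, the benzylic C2–O1 bond and the ring D enol intact under H2 on palladium.

**19 back to 17.** The C2–H and C3–H bonds are removed, restoring the C2=C3 double bond. This erases the base-labile C2 stereocentre and leaves a flat pyranone that cannot ring-open or epimerise. The forward step must add hydride to one face of C2 under catalyst control, because C9 is too remote to help, and must tolerate an acidic enol.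

**17 back to 12, 13 and 14.** Three bonds are cut: C4a–C4, C4–C3 and O1–C2. C4 is a carbonyl carbon between an aryl and an alkenyl carbon, the pattern of a carbonylative alkynylation, and O1–C2 is a phenol conjugate addition to the resulting ynone. Rings B and C fall away in one operation; 12 has one stereocentre, and 13 and 14 are commodity chemicals. The forward step must insert 14 before the alkyne couples, close the six- and not the five-membered ring, and leave C9 alone while the ortho phenol is still free.

**12 back to 7 and 11.** The C8–C9 bond is cut. C9 is the β-carbon of an alkylidene 1,3-dicarbonyl and C8 is the ortho carbon of a phenol activated by two further alkoxy groups, so this is a Friedel–Crafts-type Michael addition. The cut splits the molecule into an aromatic and a trione half of similar size and puts the creation of C9 under a chiral hydrogen-bonding catalyst. Because 7 already carries iodine on the other ortho carbon, C8 is the only site that can react and double alkylation is excluded. The price is a somewhat less nucleophilic arene, and the forward step must distinguish the two faces of 11.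

**11 back to 8 and 9.** The C9=C1' double bond is cut (Knoevenagel condensation). Both partners are commercial. The forward step must stop after one condensation, which is why the amine adduct 10 is used as a resting form of the alkene.

**7 back to 6.** The C4a–I bond is cut. In 6 the two carbons ortho to the hydroxyl are equivalent by symmetry, so only one mono-iodide can form. Iodinating before C9 and ring D exist keeps electrophilic iodine away from an oxidisable enol next to a phenol. The forward step must stop at the mono-iodide.

**6 back to 4 through 5.** The aryl C–O bond of the phenol is traced to an aryl C–C(acetyl) bond (Baeyer–Villiger oxidation, then acetate cleavage). An oxygen para to the methyl and meta to both ethers cannot be introduced by electrophilic substitution, so a carbon substituent already in that position is exchanged for oxygen. A ketone and not an aldehyde is the migration origin: with both alkoxy groups meta to the carbonyl the ring is not electron-rich at the migrating carbon, and an aldehyde would be expected to give mainly the carboxylic acid by hydride shift, whereas aryl migrates reliably in preference to methyl.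

**4 back to 2 through 3, and 2 back to 1.** The C(acyl)–CH3 bond is cut to the ester level, with 3 as the acyl donor that accepts exactly one methyl nucleophile. The two O–CH2Ph bonds are then cut to 1, in which all ring A carbons and the C6 methyl are already in place.

## Other disconnections considered

**Alternative 1:** The cut runs through ring D at C1'–C2' and C5'–C6'. C9 is carried by (4R)-5,7-dimethoxy-6-methyl-4-(2-methylpropyl)-3,4-dihydrocoumarin A1, and four carbons of ring D come from 2,2,4,4-tetramethylcyclobutane-1,3-dione A2. In the forward step the lactone enolate adds through C1' to a carbonyl of A2, the strained ring opens by retro-Claisen cleavage, and the new enolate carbon C5' acylates the lactone carbonyl. This builds ring D and releases the O1 phenol in the open triketone A3.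
- In its favour: C9 would be set in a simple, non-acidic lactone with no retro-Michael exit. This is better than the chosen plan, where C9 is made in a reversible Friedel–Crafts manifold. A2 is a cheap bulk chemical, and the fragile enol appears late.
- Against it here: the cascade needs a strong amide base, and its last acylation joins a fully substituted enolate carbon to a hindered carbonyl, so it may stop at the open-chain stage. A3 still lacks rings C and B. They would have to be added to a substrate that already holds the acidic enol and a phenol ortho to C9. The two methyl ethers would need a boron or aluminium halide at the very end, which puts C2, C9 and the phenol/enol pair at risk.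
- Comparison: on mechanism the two key steps are equals (two or three bonds, one ring). On structure and step economy the chosen step leaves only a reduction and a deprotection, whereas A3 is several steps from the target.

**Alternative 2:** The cut is the C4–C4a bond of ring C. (3R)-3-(3,5-Dimethoxy-4-methylphenoxy)-3-phenylpropanoic acid A4 is activated with trifluoroacetic anhydride and acylates the ring ortho to the ether oxygen to give (2R)-5,7-dimethoxy-6-methylflavanone A5.
- In its favour: the ether comes from a symmetric phenol, so no regiochemistry arises. C2 is taken from an enantiopure 3-hydroxy-3-phenylpropanoate by a stereospecific etherification and needs no asymmetric catalyst; this is simpler than a ligand-controlled hydride addition and at least its equal in reliability. No pressure equipment or transition metal is needed.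
- Against it here: C2 is benzylic and bears an aryloxy group, so both the etherification and the strongly acidic acylation can erode it by ionisation or elimination to the cinnamate. More seriously, A5 has nothing at C8. The side chain would have to be attached to a ring deactivated by the C4 carbonyl and lacking a free phenol for a hydrogen-bonding catalyst, so C9 would form under Lewis acid without control. The methyl ethers would still have to be cleaved.
- Comparison: A5 holds rings A, B and C and C2 but postpones the hardest carbon; the chosen plan sets C9 first and C2 last, each under its own catalyst. The front end of the alternative is shorter by two or three steps, but its back end has no defensible solution, so it is the weaker plan overall.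

**Alternative 3:** Four C–CH3 bonds of ring D are cut (two at C3', two at C5'), which turns ring D back into a 2,4,6-trihydroxyphenyl group on C9. The precursor is 7-(benzyloxy)-5-hydroxy-6-methyl-8-[(1R)-3-methyl-1-(2,4,6-trihydroxyphenyl)butyl]flavone A6 (the descriptor changes with the substituent; the spatial arrangement at C9 is that of the target). In the forward step sodium methoxide and iodomethane would methylate C3' and C5' twice each to give the 7-O-benzyl flavone A7.
- In its favour: the step mirrors the likely biogenesis, needs no trione building block and creates the acidic enol at the last moment. A7 differs from 17 only by a free 5-OH, so the endgame would be the same; on that count the plans are equal.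
- Against it: exhaustive C-methylation competes with O-methylation of the pendant phenols and of the 5-OH and with a fifth methylation at C1'. Mixtures are to be expected when the ring carries an alkyl and not an acyl group, and methoxide can also attack the flavone at C2. A6 moves the real problem upstream: its C9 carries two phloroglucinol-type rings, which makes it more prone to retro-Friedel–Crafts scrambling than C9 in 12 and harder to obtain as one enantiomer.
- Comparison: mechanistically it is four enolate alkylations with no ring closed and no stereocentre set, against a cascade forming a ring and three skeletal bonds. In step count it adds the synthesis of A6 to the same two final steps, so it is longer.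

Key step: step 7

Assumption: ring D is drawn throughout as one enol tautomer (the enols and hemiketal forms interconvert), and the catalyst antipode named in step 8 is the one expected to give 2R; should a model run show the opposite sense, the (S)-ligand is used and nothing else changes. In step 6, a model run settles the choice of squaramide.

## Route

Step 1
Reactants: 1 methyl 3,5-dihydroxy-4-methylbenzoate
Product: 2 methyl 3,5-bis(benzyloxy)-4-methylbenzoate
Conditions: BnBr (2.3 equiv), K2CO3, DMF, 60 °C
Reagents that add atoms: benzyl bromide, BrCc1ccccc1
Why: Williamson ether synthesis on the two equivalent phenols; the ester deactivates the ring, so carbon benzylation is not a concern, and it is inert to K2CO3 in DMF.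

Step 2
Reactants: 2 methyl 3,5-bis(benzyloxy)-4-methylbenzoate
Product: 4 1-[3,5-bis(benzyloxy)-4-methylphenyl]ethan-1-one, via Weinreb amide 3 (not isolated)
Conditions: MeNH(OMe)·HCl, i-PrMgCl, THF, −20 °C; then MeMgBr, −20 to 0 °C; aq. NH4Cl
Reagents that add atoms: methylmagnesium bromide, C[Mg]Br
Why: The magnesium amide of N,O-dimethylhydroxylamine, made with i-PrMgCl (too hindered to attack the ester at −20 °C), converts the ester into Weinreb amide 3; MeMgBr then adds only once, because the chelated tetrahedral adduct collapses to the ketone only on aqueous work-up (Weinreb ketone synthesis in one flask).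

Step 3
Reactants: 4 1-[3,5-bis(benzyloxy)-4-methylphenyl]ethan-1-one
Product: 6 3,5-bis(benzyloxy)-4-methylphenol, via aryl acetate 5 (not isolated)
Conditions: mCPBA, TFA, CH2Cl2, 0 °C to rt; aq. Na2SO3/NaHCO3; then K2CO3 (cat.), MeOH, rt
Reagents that add atoms: 3-chloroperoxybenzoic acid (mCPBA), O=C(OO)c1cccc(Cl)c1
Why: Baeyer–Villiger oxidation: in the Criegee adduct aryl migrates in preference to methyl, and TFA accelerates a ring that is not activated at the migrating carbon; acetate 5 shields the new, very electron-rich phenol from the peracid until K2CO3-catalysed methanolysis releases it, and benzyl ethers are inert to both stages.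

Step 4
Reactants: 6 3,5-bis(benzyloxy)-4-methylphenol
Product: 7 3,5-bis(benzyloxy)-2-iodo-4-methylphenol
Conditions: NIS (1.0 equiv), CH2Cl2, −40 to 0 °C, dark
Reagents that add atoms: N-iodosuccinimide, O=C1CCC(=O)N1I
Why: Electrophilic aromatic iodination; the two open ring carbons are equivalent and each is ortho to OH and ortho or para to both ethers, so one equivalent of NIS at low temperature should give a single mono-iodide, the first iodine slowing the second substitution.

Step 5
Reactants: 8 syncarpic acid (2,2,4,4-tetramethylcyclohexane-1,3,5-trione), 9 3-methylbutanal
Product: 11 2,2,4,4-tetramethyl-6-(3-methylbutylidene)cyclohexane-1,3,5-trione, via Mannich base 10 (not isolated)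
Conditions: piperidine (1.1 equiv), CH2Cl2, 0 °C to rt; then 1 M HCl (aq) wash
Reagents that add atoms: none
Why: Knoevenagel condensation run through the Mannich base: piperidine and 9 form an iminium ion that the acidic trione 8 attacks, and the zwitterionic adduct 10 cannot add a second molecule of 8; the acid wash protonates nitrogen and triggers β-elimination to the doubly activated alkene 11, which is used at once.

Step 6
Reactants: 7 3,5-bis(benzyloxy)-2-iodo-4-methylphenol, 11 2,2,4,4-tetramethyl-6-(3-methylbutylidene)cyclohexane-1,3,5-trione (1.2 equiv)
Product: 12 3,5-bis(benzyloxy)-2-iodo-4-methyl-6-[(1S)-1-(2-hydroxy-3,3,5,5-tetramethyl-4,6-dioxocyclohex-1-en-1-yl)-3-methylbutyl]phenol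
Conditions: squaramide from 9-amino-9-deoxy-epi-quinine or -epi-quinidine and 3,5-bis(trifluoromethyl)aniline (10 mol %; pseudoenantiomer chosen for the S configuration of 12), 4 Å MS, CH2Cl2, −20 °C
Reagents that add atoms: none
Why: Enantioselective Friedel–Crafts-type Michael addition of an electron-rich phenol to an alkylidene 1,3-dicarbonyl under a bifunctional cinchona squaramide: the two squaramide N–H bonds bind the dicarbonyl of 11 and the quinuclidine nitrogen holds the phenol O–H, so the only free ring carbon of 7 is delivered to one face of C9, followed by rearomatisation and enolisation; the catalyst alone sets C9 (9S).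

Step 7
Reactants: 12 3,5-bis(benzyloxy)-2-iodo-4-methyl-6-[(1S)-1-(2-hydroxy-3,3,5,5-tetramethyl-4,6-dioxocyclohex-1-en-1-yl)-3-methylbutyl]phenol, 13 phenylacetylene (2 equiv), 14 carbon monoxide
Product: 17 5,7-bis(benzyloxy)-8-[(1S)-1-(2-hydroxy-3,3,5,5-tetramethyl-4,6-dioxocyclohex-1-en-1-yl)-3-methylbutyl]-6-methyl-2-phenyl-4H-chromen-4-one, via ynone 15 (not isolated), via diethylaminoenone 16 (not isolated)
Conditions: PdCl2(PPh3)2 (5 mol %), CO (5 bar), Et2NH, 60 °C
Reagents that add atoms: none
Why: Carbonylative Sonogashira-type coupling followed by amine-relayed oxa-cyclisation, the known route from ortho-iodophenols, terminal alkynes and CO to flavones. PdCl2(PPh3)2 is reduced in the amine to zerovalent palladium, which adds oxidatively across C4a–I; migratory insertion of CO, favoured by the CO pressure and by the electron-rich, doubly ortho-substituted aryl group, gives an aroyl complex of divalent palladium, and transfer of the acetylide formed from 13 and the amine followed by reductive elimination makes C4a–C4 and C4–C3 in ynone 15. Diethylamine then adds to C2 of the ynone to give the β-aminoenone 16, and the neighbouring phenoxide O1 attacks the same carbon and expels the amine, which makes O1–C2. Ring C thus closes in a 6-endo-trig addition–elimination; the 5-exo-dig attack of O1 on C3 that would give the aurone is avoided because the secondary amine converts the alkyne into the enaminone first, a control element that lies in the reagent and asks nothing of the substrate. Site selectivity rests on the substrate: iodine occupies the only ring A carbon that had no substituent and the only free phenol is ortho to it, while the ring D enol is present as a hindered diethylammonium enolate that is a poor acyl acceptor. No stereocentre is formed; C9 is a spectator, and the moderate temperature is chosen to keep retro-Michael ionisation at C9 slow while the ortho phenol is still free, a pathway that is closed once O1 is part of the pyranone. Copper is left out so that direct alkynylation of the iodide, which would end in a benzofuran, does not compete with carbonylation.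

Step 8
Reactants: 17 5,7-bis(benzyloxy)-8-[(1S)-1-(2-hydroxy-3,3,5,5-tetramethyl-4,6-dioxocyclohex-1-en-1-yl)-3-methylbutyl]-6-methyl-2-phenyl-4H-chromen-4-one
Product: 19 (2R)-5,7-bis(benzyloxy)-8-[(1S)-1-(2-hydroxy-3,3,5,5-tetramethyl-4,6-dioxocyclohex-1-en-1-yl)-3-methylbutyl]-6-methyl-2-phenyl-2,3-dihydro-4H-chromen-4-one, via bis-silyl ether 18 (not isolated)
Conditions: Cu(OAc)2 (5 mol %), (R)-DTBM-SEGPHOS (5.5 mol %), (EtO)2MeSiH (4 equiv), THF, 0 °C to rt; then AcOH, H2O/THF, 0 °C
Reagents that add atoms: none
Why: Copper hydride-catalysed asymmetric conjugate reduction of a chromen-4-one: ligated CuH formed from Cu(OAc)2 and the silane first silylates the acidic enol with loss of H2 (hence the excess of silane), then adds hydride to C2 of the vinylogous ester, and the copper enolate is trapped as a silyl enol ether, so 18 is protected from carbonyl reduction and retro-oxa-Michael opening until mild acid hydrolysis releases ketone and enol. The face of C2 is chosen by the bulky bisphosphine (catalyst control, 2R with the (R)-ligand as assumed above); C9 is four bonds away and is not touched.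

Step 9
Reactants: 19 (2R)-5,7-bis(benzyloxy)-8-[(1S)-1-(2-hydroxy-3,3,5,5-tetramethyl-4,6-dioxocyclohex-1-en-1-yl)-3-methylbutyl]-6-methyl-2-phenyl-2,3-dihydro-4H-chromen-4-one
Product: 20 (2R)-5,7-dihydroxy-8-[(1S)-1-(2-hydroxy-3,3,5,5-tetramethyl-4,6-dioxocyclohex-1-en-1-yl)-3-methylbutyl]-6-methyl-2-phenyl-2,3-dihydro-4H-chromen-4-one (target)
Conditions: H2 (1 atm), 10% Pd/C, EtOAc, rt
Reagents that add atoms: none
Why: Hydrogenolysis of the two benzyl aryl ethers in a neutral medium, where neither C2 (base-labile) nor C9 and the phenol/enol pair (acid-labile) are exposed; the hydrogen-bonded aryl ketone, the fully substituted enol double bond and the C2–O1 bond react much more slowly than O-benzyl groups at 1 atm, and the reaction is stopped when 19 is consumed.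

## Compound list

1 | methyl 3,5-dihydroxy-4-methylbenzoate | COC(=O)c1cc(O)c(C)c(O)c1 | starting material
2 | methyl 3,5-bis(benzyloxy)-4-methylbenzoate | COC(=O)c1cc(OCc2ccccc2)c(C)c(OCc2ccccc2)c1 | intermediate
3 | 3,5-bis(benzyloxy)-N-methoxy-N,4-dimethylbenzamide (Weinreb amide) | CON(C)C(=O)c1cc(OCc2ccccc2)c(C)c(OCc2ccccc2)c1 | intermediate
4 | 1-[3,5-bis(benzyloxy)-4-methylphenyl]ethan-1-one | CC(=O)c1cc(OCc2ccccc2)c(C)c(OCc2ccccc2)c1 | intermediate
5 | 3,5-bis(benzyloxy)-4-methylphenyl acetate | CC(=O)Oc1cc(OCc2ccccc2)c(C)c(OCc2ccccc2)c1 | intermediate
6 | 3,5-bis(benzyloxy)-4-methylphenol | Cc1c(OCc2ccccc2)cc(O)cc1OCc1ccccc1 | intermediate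
7 | 3,5-bis(benzyloxy)-2-iodo-4-methylphenol | Cc1c(OCc2ccccc2)cc(O)c(I)c1OCc1ccccc1 | intermediate
8 | syncarpic acid (2,2,4,4-tetramethylcyclohexane-1,3,5-trione) | CC1(C)C(=O)CC(=O)C(C)(C)C1=O | starting material
9 | 3-methylbutanal | CC(C)CC=O | starting material
10 | 5-hydroxy-2,2,6,6-tetramethyl-4-[3-methyl-1-(piperidin-1-yl)butyl]cyclohex-4-ene-1,3-dione (racemic Mannich base, drawn as the neutral enol) | CC(C)CC(N1CCCCC1)C1=C(O)C(C)(C)C(=O)C(C)(C)C1=O | intermediate
11 | 2,2,4,4-tetramethyl-6-(3-methylbutylidene)cyclohexane-1,3,5-trione | CC(C)CC=C1C(=O)C(C)(C)C(=O)C(C)(C)C1=O | intermediate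
12 | 3,5-bis(benzyloxy)-2-iodo-4-methyl-6-[(1S)-1-(2-hydroxy-3,3,5,5-tetramethyl-4,6-dioxocyclohex-1-en-1-yl)-3-methylbutyl]phenol | Cc1c(OCc2ccccc2)c(I)c(O)c([C@H](CC(C)C)C2=C(O)C(C)(C)C(=O)C(C)(C)C2=O)c1OCc1ccccc1 | intermediate
13 | phenylacetylene | C#Cc1ccccc1 | starting material
14 | carbon monoxide | [C-]#[O+] | starting material
15 | 1-{2,4-bis(benzyloxy)-6-hydroxy-5-[(1S)-1-(2-hydroxy-3,3,5,5-tetramethyl-4,6-dioxocyclohex-1-en-1-yl)-3-methylbutyl]-3-methylphenyl}-3-phenylprop-2-yn-1-one | Cc1c(OCc2ccccc2)c(C(=O)C#Cc2ccccc2)c(O)c([C@H](CC(C)C)C2=C(O)C(C)(C)C(=O)C(C)(C)C2=O)c1OCc1ccccc1 | intermediate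
16 | 1-{2,4-bis(benzyloxy)-6-hydroxy-5-[(1S)-1-(2-hydroxy-3,3,5,5-tetramethyl-4,6-dioxocyclohex-1-en-1-yl)-3-methylbutyl]-3-methylphenyl}-3-(diethylamino)-3-phenylprop-2-en-1-one (alkene geometry not defined) | Cc1c(OCc2ccccc2)c(C(=O)C=C(N(CC)CC)c2ccccc2)c(O)c([C@H](CC(C)C)C2=C(O)C(C)(C)C(=O)C(C)(C)C2=O)c1OCc1ccccc1 | intermediate
17 | 5,7-bis(benzyloxy)-8-[(1S)-1-(2-hydroxy-3,3,5,5-tetramethyl-4,6-dioxocyclohex-1-en-1-yl)-3-methylbutyl]-6-methyl-2-phenyl-4H-chromen-4-one | Cc1c(OCc2ccccc2)c2c(c([C@H](CC(C)C)C3=C(O)C(C)(C)C(=O)C(C)(C)C3=O)c1OCc1ccccc1)OC(c1ccccc1)=CC2=O | intermediate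
18 | (2R)-5,7-bis(benzyloxy)-4-{[diethoxy(methyl)silyl]oxy}-8-[(1S)-1-(2-{[diethoxy(methyl)silyl]oxy}-3,3,5,5-tetramethyl-4,6-dioxocyclohex-1-en-1-yl)-3-methylbutyl]-6-methyl-2-phenyl-2H-chromene | Cc1c(OCc2ccccc2)c2c(c([C@H](CC(C)C)C3=C(O[Si](C)(OCC)OCC)C(C)(C)C(=O)C(C)(C)C3=O)c1OCc1ccccc1)O[C@@H](c1ccccc1)C=C2O[Si](C)(OCC)OCC | intermediate
19 | (2R)-5,7-bis(benzyloxy)-8-[(1S)-1-(2-hydroxy-3,3,5,5-tetramethyl-4,6-dioxocyclohex-1-en-1-yl)-3-methylbutyl]-6-methyl-2-phenyl-2,3-dihydro-4H-chromen-4-one | Cc1c(OCc2ccccc2)c2c(c([C@H](CC(C)C)C3=C(O)C(C)(C)C(=O)C(C)(C)C3=O)c1OCc1ccccc1)O[C@@H](c1ccccc1)CC2=O | intermediate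
20 | (2R)-5,7-dihydroxy-8-[(1S)-1-(2-hydroxy-3,3,5,5-tetramethyl-4,6-dioxocyclohex-1-en-1-yl)-3-methylbutyl]-6-methyl-2-phenyl-2,3-dihydro-4H-chromen-4-one | Cc1c(O)c2c(c([C@H](CC(C)C)C3=C(O)C(C)(C)C(=O)C(C)(C)C3=O)c1O)O[C@@H](c1ccccc1)CC2=O | target

## Step count and least certain steps

Total: 9 steps. Longest linear sequence: 8 steps (steps 1, 2, 3, 4, 6, 7, 8, 9 from compound 1); step 5 is a one-step side branch.

**Step 7 (key step).** What may go wrong: slow oxidative addition and carbonylation at an iodide flanked by a phenoxide and a benzyloxy group, so that protodeiodination or capture of the aroyl palladium species by diethylamine (amide formation) takes over; and partial loss of configuration at C9 by retro-Michael ionisation in warm amine before O1 is incorporated. Fallback (organomagnesium acylation in place of carbonylation): setting out from 12, both O–H groups are deprotonated with MeMgCl and iodine–magnesium exchange with i-PrMgCl·LiCl at −20 °C gives the arylmagnesium species. This is acylated with N-methoxy-N-methyl-3-phenylprop-2-ynamide F1 (from phenylpropiolic acid) to give ynone 15 after quench. Stirring 15 with Et2NH in EtOH at room temperature should lead through 16 to 17, where the route is rejoined. No CO, no palladium and no heating are involved.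

**Step 6.** What may go wrong: poor facial selectivity at C9; stalling of the catalyst because the enol of the product is acidic enough to protonate the quinuclidine nitrogen; lower ring nucleophilicity caused by the iodine; and base-induced deconjugation of 11. Fallback (resolution in place of asymmetric catalysis): setting out from 7 and 11, the addition is run with an achiral amine base (Et3N, CH2Cl2, rt) to give the racemate of 12, rac-3,5-bis(benzyloxy)-2-iodo-4-methyl-6-[1-(2-hydroxy-3,3,5,5-tetramethyl-4,6-dioxocyclohex-1-en-1-yl)-3-methylbutyl]phenol F2. F2 is resolved by preparative chromatography on a chiral stationary phase; the (S)-enantiomer is 12, where the route is rejoined. The other enantiomer could in principle be racemised through the retro-Michael/Michael equilibrium and recycled.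

**Step 8.** What may go wrong: low reactivity of the β-aryl vinylogous ester towards the bulky ligated hydride; a mismatch between the ligand and the resident C9 centre that lowers facial selectivity at C2; or epimerisation at C2 by ring opening of the enolate during work-up. Fallback (separation of diastereomers in place of catalyst control): setting out from 17, conjugate reduction with an achiral, more reactive copper hydride [Cu(OAc)2, 1,2-bis(diphenylphosphino)benzene, (EtO)2MeSiH, t-BuOH, toluene] should give 19 together with its C2 epimer, (2S)-5,7-bis(benzyloxy)-8-[(1S)-1-(2-hydroxy-3,3,5,5-tetramethyl-4,6-dioxocyclohex-1-en-1-yl)-3-methylbutyl]-6-methyl-2-phenyl-2,3-dihydro-4H-chromen-4-one F3. The two are diastereomers and are separated by chromatography; 19 rejoins the route, and F3 can be returned to 17 by dehydrogenation with DDQ.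

**Step 4.** What may go wrong: over-iodination at the second ortho carbon, or loss of iodine from the very electron-rich ring on exposure to acid or light during purification. Fallback (reversed order of alkylation and iodination): setting out from 6, the squaramide-catalysed addition to 11 (catalyst of the sense that delivers the S adduct) is carried out first and gives 3,5-bis(benzyloxy)-2-[(1S)-1-(2-hydroxy-3,3,5,5-tetramethyl-4,6-dioxocyclohex-1-en-1-yl)-3-methylbutyl]-4-methylphenol F4. Its single remaining ring carbon is then iodinated (NIS, CH2Cl2, −40 °C, no base) to give 12, where the route is rejoined. This order is held in reserve because electrophilic iodine then meets the ring D enol next to a free phenol, and because 6 could be alkylated twice.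

**Step 3.** What may go wrong: slow aryl migration, because both alkoxy groups are meta to the migrating carbon, with oxidation of the electron-rich ring by the peracid as the competing process. Fallback (hydroperoxide rearrangement in place of Baeyer–Villiger oxidation): setting out from 2, excess MeMgBr in THF gives 2-[3,5-bis(benzyloxy)-4-methylphenyl]propan-2-ol F5. Treatment with H2O2 and BF3·OEt2 in CH2Cl2 at 0 °C (Hock rearrangement of the tertiary benzylic hydroperoxide, with loss of acetone) should give 6, where the route is rejoined; compounds 3, 4 and 5 are then not needed.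

## Further compounds

F1 | step 7 | N-methoxy-N-methyl-3-phenylprop-2-ynamide | CON(C)C(=O)C#Cc1ccccc1
F2 | step 6 | rac-3,5-bis(benzyloxy)-2-iodo-4-methyl-6-[1-(2-hydroxy-3,3,5,5-tetramethyl-4,6-dioxocyclohex-1-en-1-yl)-3-methylbutyl]phenol | Cc1c(OCc2ccccc2)c(I)c(O)c(C(CC(C)C)C2=C(O)C(C)(C)C(=O)C(C)(C)C2=O)c1OCc1ccccc1
F3 | step 8 | (2S)-5,7-bis(benzyloxy)-8-[(1S)-1-(2-hydroxy-3,3,5,5-tetramethyl-4,6-dioxocyclohex-1-en-1-yl)-3-methylbutyl]-6-methyl-2-phenyl-2,3-dihydro-4H-chromen-4-one | Cc1c(OCc2ccccc2)c2c(c([C@H](CC(C)C)C3=C(O)C(C)(C)C(=O)C(C)(C)C3=O)c1OCc1ccccc1)O[C@H](c1ccccc1)CC2=O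
F4 | step 4 | 3,5-bis(benzyloxy)-2-[(1S)-1-(2-hydroxy-3,3,5,5-tetramethyl-4,6-dioxocyclohex-1-en-1-yl)-3-methylbutyl]-4-methylphenol | Cc1c(OCc2ccccc2)cc(O)c([C@H](CC(C)C)C2=C(O)C(C)(C)C(=O)C(C)(C)C2=O)c1OCc1ccccc1
F5 | step 3 | 2-[3,5-bis(benzyloxy)-4-methylphenyl]propan-2-ol | CC(C)(O)c1cc(OCc2ccccc2)c(C)c(OCc2ccccc2)c1
A1 | alternative 1 | (4R)-5,7-dimethoxy-6-methyl-4-(2-methylpropyl)-3,4-dihydro-2H-chromen-2-one | COc1cc2OC(=O)C[C@@H](CC(C)C)c2c(OC)c1C
A2 | alternative 1 | 2,2,4,4-tetramethylcyclobutane-1,3-dione | CC1(C)C(=O)C(C)(C)C1=O
A3 | alternative 1 | 2-[(1S)-1-(2-hydroxy-4,6-dimethoxy-5-methylphenyl)-3-methylbutyl]syncarpic acid, enol form | COc1cc(O)c([C@H](CC(C)C)C2=C(O)C(C)(C)C(=O)C(C)(C)C2=O)c(OC)c1C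
A4 | alternative 2 | (3R)-3-(3,5-dimethoxy-4-methylphenoxy)-3-phenylpropanoic acid | COc1cc(O[C@@H](c2ccccc2)CC(=O)O)cc(OC)c1C
A5 | alternative 2 | (2R)-5,7-dimethoxy-6-methylflavanone | COc1cc2O[C@@H](c3ccccc3)CC(=O)c2c(OC)c1C
A6 | alternative 3 | 7-(benzyloxy)-5-hydroxy-6-methyl-8-[(1R)-3-methyl-1-(2,4,6-trihydroxyphenyl)butyl]-2-phenyl-4H-chromen-4-one | Cc1c(O)c2c(c([C@H](CC(C)C)c3c(O)cc(O)cc3O)c1OCc1ccccc1)OC(c1ccccc1)=CC2=O
A7 | alternative 3 | 7-(benzyloxy)-5-hydroxy-8-[(1S)-1-(2-hydroxy-3,3,5,5-tetramethyl-4,6-dioxocyclohex-1-en-1-yl)-3-methylbutyl]-6-methyl-2-phenyl-4H-chromen-4-one | Cc1c(O)c2c(c([C@H](CC(C)C)C3=C(O)C(C)(C)C(=O)C(C)(C)C3=O)c1OCc1ccccc1)OC(c1ccccc1)=CC2=O
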